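**Retrosynthetic overview**
- Target ⇐ reduction of the para-quinone ⇐ oxidative demethylation of a 2,5-dimethoxyanilide macrolactam; C7 carbamate and C15 desilylation come late.
- Macrolactam (second ring formed, 19-membered) ⇐ intramolecular Cu-mediated N-arylation of a (2E,4Z)-dienamide onto an aryl bromide.
- Dienamide ⇐ Sonogashira coupling and Z-selective semi-reduction at C4–C5; C6/C7 ⇐ syn-propargylation of a C7 enal; C8=C9 ⇐ cross-metathesis with methacrolein; C10/C11 ⇐ syn-crotylboration of an α-methoxy aldehyde; C12 ⇐ CBS reduction.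
- Key disconnection C14–C15: cis-γ-butyrolactone (first ring, temporary) ⇐ NHC homoenolate of crotonaldehyde (nucleophilic β-carbon) plus an aryl aldehyde, two normally electrophilic carbons joined, C14 and C15 set together.
- Ring order: γ-lactone (step 2, opened in step 3), then the macrolactam (step 20); the arene is bought.

Assumption: carbons are numbered C1 (amide carbonyl) to C15 (benzylic carbinol) along the ansa chain, and bromo-salicylaldehyde 1 is taken as a catalogue compound.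

**Route**

Step 1
Reactants: 1 3-bromo-2-hydroxy-5-methoxybenzaldehyde
Product: 2 3-bromo-2,5-dimethoxybenzaldehyde
Conditions: MeI, K2CO3, DMF, rt
Reagents that add atoms: iodomethane, CI
Why: Williamson O-methylation of the acidic phenol under mild base; no stereocenter.

Step 2
Reactants: 2 3-bromo-2,5-dimethoxybenzaldehyde; 3 (E)-but-2-enal
Product: 4 (4S,5R)-5-(3-bromo-2,5-dimethoxyphenyl)-4-methyldihydrofuran-2(3H)-one
Conditions: chiral aminoindanol-derived N-mesityl triazolium chloride (10 mol%, enantiomer giving 4S,5R), DBU (10 mol%), Ti(OiPr)4 (20 mol%), CH2Cl2, rt, slow addition of 3 (2 equiv)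
Reagents that add atoms: none
Why: Proposed new method: the carbene adds to 3 to give a Breslow intermediate whose β-carbon (homoenolate, future C14) attacks the Ti-activated aldehyde carbon of 2 (future C15), and the alkoxide then closes on the acyl azolium to release the cis-lactone, the chiral triazolium setting 14S and 15R in one event; the closest known reaction type is the cis-selective NHC-catalysed enal/aryl aldehyde γ-butyrolactone annulation and its Ti(OiPr)4-cooperative enantioselective enal dimerisation, so high ee for this cross pair is an extrapolation.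

Step 3
Reactants: 4 (4S,5R)-5-(3-bromo-2,5-dimethoxyphenyl)-4-methyldihydrofuran-2(3H)-one
Product: 5 (3S,4R)-4-(3-bromo-2,5-dimethoxyphenyl)-4-hydroxy-N-methoxy-N,3-dimethylbutanamide
Conditions: MeNH(OMe)·HCl, AlMe3, CH2Cl2, 0 °C to rt; crude used directly
Reagents that add atoms: N,O-dimethylhydroxylamine hydrochloride, CNOC.Cl
Why: Weinreb aminolysis by the aluminium amide opens the lactone at the acyl carbon (C12) without touching C14 or C15.

Step 4
Reactants: 5 (3S,4R)-4-(3-bromo-2,5-dimethoxyphenyl)-4-hydroxy-N-methoxy-N,3-dimethylbutanamide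
Product: 6 (3S,4R)-4-(3-bromo-2,5-dimethoxyphenyl)-4-[(tert-butyldimethylsilyl)oxy]-N-methoxy-N,3-dimethylbutanamide
Conditions: TBSOTf, 2,6-lutidine, CH2Cl2, −78 to 0 °C
Reagents that add atoms: tert-butyldimethylsilyl trifluoromethanesulfonate, CC(C)(C)[Si](C)(C)OS(=O)(=O)C(F)(F)F
Why: Silylation with the reactive triflate outruns relactonisation and masks C15–OH through both later O-methylations.

Step 5
Reactants: 6 (3S,4R)-4-(3-bromo-2,5-dimethoxyphenyl)-4-[(tert-butyldimethylsilyl)oxy]-N-methoxy-N,3-dimethylbutanamide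
Product: 7 (6S,7R)-7-(3-bromo-2,5-dimethoxyphenyl)-7-[(tert-butyldimethylsilyl)oxy]-2,6-dimethylhept-2-en-4-one
Conditions: Me2C=CHMgBr (2.5 equiv), THF, 0 °C; aq. NH4Cl
Reagents that add atoms: 2-methyl-1-propenylmagnesium bromide, CC(C)=C[Mg]Br
Why: Weinreb ketone synthesis, in which the stable magnesium chelate prevents over-addition and the alkenyl Grignard does not exchange with the aryl bromide at 0 °C.

Step 6
Reactants: 7 (6S,7R)-7-(3-bromo-2,5-dimethoxyphenyl)-7-[(tert-butyldimethylsilyl)oxy]-2,6-dimethylhept-2-en-4-one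
Product: 8 (4S,6S,7R)-7-(3-bromo-2,5-dimethoxyphenyl)-7-[(tert-butyldimethylsilyl)oxy]-2,6-dimethylhept-2-en-4-ol
Conditions: (R)-2-methyl-CBS-oxazaborolidine (0.5 equiv), catecholborane (2 equiv), toluene, −78 °C
Reagents that add atoms: none
Why: Corey–Bakshi–Shibata 1,2-reduction, in which the (R)-catalyst treats the trisubstituted alkenyl group as the large substituent and delivers hydride to give 12S under reagent control.

Step 7
Reactants: 8 (4S,6S,7R)-7-(3-bromo-2,5-dimethoxyphenyl)-7-[(tert-butyldimethylsilyl)oxy]-2,6-dimethylhept-2-en-4-ol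
Product: 9 (4S,6S,7R)-7-(3-bromo-2,5-dimethoxyphenyl)-7-[(tert-butyldimethylsilyl)oxy]-4-methoxy-2,6-dimethylhept-2-ene
Conditions: NaH, MeI, THF/DMF, 0 °C to rt
Reagents that add atoms: iodomethane, CI
Why: Williamson etherification installs the C12 methyl ether without touching any stereocenter.

Step 8
Reactants: 9 (4S,6S,7R)-7-(3-bromo-2,5-dimethoxyphenyl)-7-[(tert-butyldimethylsilyl)oxy]-4-methoxy-2,6-dimethylhept-2-ene
Product: 10 (2S,4S,5R)-5-(3-bromo-2,5-dimethoxyphenyl)-5-[(tert-butyldimethylsilyl)oxy]-2-methoxy-4-methylpentanal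
Conditions: O3, CH2Cl2/MeOH, −78 °C (Sudan red end point); PPh3
Reagents that add atoms: ozone, [O-][O+]=O
Why: Ozonolysis with reductive work-up cleaves the electron-rich trisubstituted alkene much faster than the arene and releases the α-methoxy aldehyde (C11).

Step 9
Reactants: 10 (2S,4S,5R)-5-(3-bromo-2,5-dimethoxyphenyl)-5-[(tert-butyldimethylsilyl)oxy]-2-methoxy-4-methylpentanal
Product: 11 (3S,4R,5S,7S,8R)-8-(3-bromo-2,5-dimethoxyphenyl)-8-[(tert-butyldimethylsilyl)oxy]-5-methoxy-3,7-dimethyloct-1-en-4-ol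
Conditions: (Z)-crotylboronic acid pinacol ester, (R)-TRIP [(R)-3,3′-bis(2,4,6-triisopropylphenyl)-1,1′-binaphthyl-2,2′-diyl hydrogen phosphate] (5 mol%), 4 Å MS, toluene, −30 °C to rt
Reagents that add atoms: (Z)-crotylboronic acid pinacol ester, C/C=C\CB1OC(C)(C)C(C)(C)O1
Why: Chiral phosphoric acid-catalysed crotylboration through a closed Zimmerman–Traxler chair, where the (Z)-crotyl geometry gives 10,11-syn and both catalyst and the Cornforth preference of the α-methoxy aldehyde direct Re-face attack (11R, 11,12-anti).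

Step 10
Reactants: 11 (3S,4R,5S,7S,8R)-8-(3-bromo-2,5-dimethoxyphenyl)-8-[(tert-butyldimethylsilyl)oxy]-5-methoxy-3,7-dimethyloct-1-en-4-ol
Product: 12 (3S,4R,5S,7S,8R)-8-(3-bromo-2,5-dimethoxyphenyl)-8-[(tert-butyldimethylsilyl)oxy]-4,5-dimethoxy-3,7-dimethyloct-1-ene
Conditions: NaH, MeI, THF/DMF, 0 °C to rt
Reagents that add atoms: iodomethane, CI
Why: Williamson methylation of C11–OH completes the anti-dimethoxy unit.

Step 11
Reactants: 12 (3S,4R,5S,7S,8R)-8-(3-bromo-2,5-dimethoxyphenyl)-8-[(tert-butyldimethylsilyl)oxy]-4,5-dimethoxy-3,7-dimethyloct-1-ene; 13 2-methylprop-2-enal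
Product: 14 (2E,4S,5R,6S,8S,9R)-9-(3-bromo-2,5-dimethoxyphenyl)-9-[(tert-butyldimethylsilyl)oxy]-5,6-dimethoxy-2,4,8-trimethylnon-2-enal
Conditions: second-generation Hoveyda–Grubbs catalyst (10 mol%), 13 (10 equiv), CH2Cl2, 40 °C
Reagents that add atoms: none
Why: Olefin cross-metathesis of the α-branched terminal alkene with excess methacrolein gives the thermodynamically favoured (E)-trisubstituted enal (C8=C9).

Step 12
Reactants: 15 but-3-yn-2-ol
Product: 16 but-3-yn-2-yl methanesulfonate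
Conditions: MsCl, Et3N, CH2Cl2, −78 to 0 °C
Reagents that add atoms: methanesulfonyl chloride, CS(=O)(=O)Cl
Why: O-sulfonylation with retention at carbon.

Step 13
Reactants: 16 but-3-yn-2-yl methanesulfonate
Product: 17 tributyl(buta-1,2-dien-1-yl)stannane
Conditions: Bu3SnH, LiN(iPr)2, THF, 0 °C; CuBr·SMe2, −78 °C; then 16, −78 °C
Reagents that add atoms: tributyltin hydride, CCCC[SnH](CCCC)CCCC
Why: anti-SN2′ displacement of the propargylic mesylate by the stannylcopper reagent transfers central to axial chirality and gives the allene.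

Step 14
Reactants: 14 (2E,4S,5R,6S,8S,9R)-9-(3-bromo-2,5-dimethoxyphenyl)-9-[(tert-butyldimethylsilyl)oxy]-5,6-dimethoxy-2,4,8-trimethylnon-2-enal; 17 tributyl(buta-1,2-dien-1-yl)stannane (enantiomer giving 3S,4R in 18)
Product: 18 (3S,4R,5E,7S,8R,9S,11S,12R)-12-(3-bromo-2,5-dimethoxyphenyl)-12-[(tert-butyldimethylsilyl)oxy]-8,9-dimethoxy-3,5,7,11-tetramethyldodec-5-en-1-yn-4-ol
Conditions: BF3·OEt2 (2 equiv), CH2Cl2, −78 °C
Reagents that add atoms: none
Why: Marshall propargylation, a BF3-promoted anti-SE2′ addition through an open transition state that gives the syn homopropargylic alcohol, the allene axis fixing 6S and the syn preference 7R.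

Step 15
Reactants: 19 diethyl 2-methylpropanedioate; 20 triiodomethane
Product: 21 diethyl 2-(diiodomethyl)-2-methylpropanedioate
Conditions: NaH, Et2O, reflux
Reagents that add atoms: none
Why: C-alkylation of the malonate sodium enolate by iodoform (formal diiodomethylation).

Step 16
Reactants: 21 diethyl 2-(diiodomethyl)-2-methylpropanedioate
Product: 22 (E)-3-iodo-2-methylprop-2-enoic acid
Conditions: KOH, EtOH/H2O, reflux; aq. HCl
Reagents that add atoms: potassium hydroxide, [K+].[OH-]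
Why: Saponification followed by decarboxylative elimination of iodide (Grob-type fragmentation) gives only the (E)-iodoacrylic acid.

Step 17
Reactants: 22 (E)-3-iodo-2-methylprop-2-enoic acid
Product: 24 (E)-3-iodo-2-methylprop-2-enamide, via acid chloride 23 (not isolated)
Conditions: (COCl)2, cat. DMF, CH2Cl2, 0 °C to rt; then NH3 (0.5 M in dioxane), 0 °C
Reagents that add atoms: oxalyl chloride, O=C(Cl)C(Cl)=O; ammonia, N
Why: Acid chloride formation and ammonolysis proceed with retention of the E geometry.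

Step 18
Reactants: 18 (3S,4R,5E,7S,8R,9S,11S,12R)-12-(3-bromo-2,5-dimethoxyphenyl)-12-[(tert-butyldimethylsilyl)oxy]-8,9-dimethoxy-3,5,7,11-tetramethyldodec-5-en-1-yn-4-ol; 24 (E)-3-iodo-2-methylprop-2-enamide
Product: 25 (2E,6S,7R,8E,10S,11R,12S,14S,15R)-15-(3-bromo-2,5-dimethoxyphenyl)-15-[(tert-butyldimethylsilyl)oxy]-7-hydroxy-11,12-dimethoxy-2,6,8,10,14-pentamethylpentadeca-2,8-dien-4-ynamide
Conditions: Pd(PPh3)2Cl2 (5 mol%), CuI (10 mol%), Et3N, THF, rt
Reagents that add atoms: none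
Why: Sonogashira coupling, in which the vinyl iodide reacts far faster than the hindered electron-rich aryl bromide and the alkene geometry is retained.

Step 19
Reactants: 25 (2E,6S,7R,8E,10S,11R,12S,14S,15R)-15-(3-bromo-2,5-dimethoxyphenyl)-15-[(tert-butyldimethylsilyl)oxy]-7-hydroxy-11,12-dimethoxy-2,6,8,10,14-pentamethylpentadeca-2,8-dien-4-ynamide
Product: 26 (2E,4Z,6S,7R,8E,10S,11R,12S,14S,15R)-15-(3-bromo-2,5-dimethoxyphenyl)-15-[(tert-butyldimethylsilyl)oxy]-7-hydroxy-11,12-dimethoxy-2,6,8,10,14-pentamethylpentadeca-2,4,8-trienamide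
Conditions: Zn dust activated with Cu(OAc)2 and AgNO3, MeOH/H2O (1:1), 40 °C
Reagents that add atoms: none
Why: Boland semi-reduction, in which activated zinc in protic medium reduces only the conjugated alkyne by syn delivery of hydrogen to give the 4Z alkene.

Step 20
Reactants: 26 (2E,4Z,6S,7R,8E,10S,11R,12S,14S,15R)-15-(3-bromo-2,5-dimethoxyphenyl)-15-[(tert-butyldimethylsilyl)oxy]-7-hydroxy-11,12-dimethoxy-2,6,8,10,14-pentamethylpentadeca-2,4,8-trienamide
Product: 27 macrolactam (N-aryl lactam of 26; 7-OH; 15-OTBS; arene di-OMe)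
Conditions: CuI (50 mol%), MeNHCH2CH2NHMe (1 equiv), K2CO3 (3 equiv), toluene, 100 °C, 2 mM
Reagents that add atoms: none
Why: Intramolecular Goldberg (Ullmann-type) N-arylation of the primary amide at high dilution closes the 19-membered lactam, amides being arylated in preference to the secondary alcohol.

Step 21
Reactants: 27 macrolactam (N-aryl lactam of 26; 7-OH; 15-OTBS; arene di-OMe)
Product: 29 C7 carbamate of macrolactam 27 (15-OTBS; arene di-OMe), via trichloroacetyl carbamate 28 (not isolated)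
Conditions: Cl3CC(O)NCO, CH2Cl2, 0 °C; then K2CO3, MeOH, 0 °C to rt
Reagents that add atoms: trichloroacetyl isocyanate, O=C=NC(=O)C(Cl)(Cl)Cl
Why: Carbamoylation of the only free hydroxyl (C7) by the acyl isocyanate and mild methanolysis of the trichloroacetyl group, with retention at C7.

Step 22
Reactants: 29 C7 carbamate of macrolactam 27 (15-OTBS; arene di-OMe)
Product: 30 para-quinone macrolactam (15-OTBS; C7 carbamate)
Conditions: (NH4)2Ce(NO3)6 (2.5 equiv), MeCN/H2O (4:1), 0 °C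
Reagents that add atoms: water, O
Why: Oxidative demethylation of the para-dimethoxy anilide by single-electron oxidation and attack of water gives the para-quinone while the silyl ether shields the benzylic position.

Step 23
Reactants: 30 para-quinone macrolactam (15-OTBS; C7 carbamate)
Product: 32 target CNP0532580.1 (hydroquinone), via desilylated quinone 31 (not isolated)
Conditions: 48% aq. HF, MeCN, 0 °C to rt; NaHCO3; then aq. Na2S2O4, EtOAc, rt, under Ar
Reagents that add atoms: none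
Why: Fluoride-mediated desilylation frees C15–OH and dithionite reduction of the quinone gives the hydroquinone, with no stereocenter affected.

**Compound list**

1 | 3-bromo-2-hydroxy-5-methoxybenzaldehyde | COc1cc(Br)c(O)c(C=O)c1 | starting material
2 | 3-bromo-2,5-dimethoxybenzaldehyde | COc1cc(Br)c(OC)c(C=O)c1 | intermediate
3 | (E)-but-2-enal (crotonaldehyde) | C/C=C/C=O | starting material
4 | (4S,5R)-5-(3-bromo-2,5-dimethoxyphenyl)-4-methyldihydrofuran-2(3H)-one (cis) | COc1cc(Br)c(OC)c(c1)[C@@H]2OC(=O)C[C@@H]2C | intermediate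
5 | (3S,4R)-4-(3-bromo-2,5-dimethoxyphenyl)-4-hydroxy-N-methoxy-N,3-dimethylbutanamide | COc1cc(Br)c(OC)c(c1)[C@H](O)[C@@H](C)CC(=O)N(C)OC | intermediate
6 | (3S,4R)-4-(3-bromo-2,5-dimethoxyphenyl)-4-[(tert-butyldimethylsilyl)oxy]-N-methoxy-N,3-dimethylbutanamide | COc1cc(Br)c(OC)c(c1)[C@H](O[Si](C)(C)C(C)(C)C)[C@@H](C)CC(=O)N(C)OC | intermediate
7 | (6S,7R)-7-(3-bromo-2,5-dimethoxyphenyl)-7-[(tert-butyldimethylsilyl)oxy]-2,6-dimethylhept-2-en-4-one | COc1cc(Br)c(OC)c(c1)[C@H](O[Si](C)(C)C(C)(C)C)[C@@H](C)CC(=O)C=C(C)C | intermediate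
8 | (4S,6S,7R)-7-(3-bromo-2,5-dimethoxyphenyl)-7-[(tert-butyldimethylsilyl)oxy]-2,6-dimethylhept-2-en-4-ol | COc1cc(Br)c(OC)c(c1)[C@H](O[Si](C)(C)C(C)(C)C)[C@@H](C)C[C@H](O)C=C(C)C | intermediate
9 | (4S,6S,7R)-7-(3-bromo-2,5-dimethoxyphenyl)-7-[(tert-butyldimethylsilyl)oxy]-4-methoxy-2,6-dimethylhept-2-ene | COc1cc(Br)c(OC)c(c1)[C@H](O[Si](C)(C)C(C)(C)C)[C@@H](C)C[C@H](OC)C=C(C)C | intermediate
10 | (2S,4S,5R)-5-(3-bromo-2,5-dimethoxyphenyl)-5-[(tert-butyldimethylsilyl)oxy]-2-methoxy-4-methylpentanal | COc1cc(Br)c(OC)c(c1)[C@H](O[Si](C)(C)C(C)(C)C)[C@@H](C)C[C@H](OC)C=O | intermediate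
11 | (3S,4R,5S,7S,8R)-8-(3-bromo-2,5-dimethoxyphenyl)-8-[(tert-butyldimethylsilyl)oxy]-5-methoxy-3,7-dimethyloct-1-en-4-ol | COc1cc(Br)c(OC)c(c1)[C@H](O[Si](C)(C)C(C)(C)C)[C@@H](C)C[C@H](OC)[C@H](O)[C@@H](C)C=C | intermediate
12 | (3S,4R,5S,7S,8R)-8-(3-bromo-2,5-dimethoxyphenyl)-8-[(tert-butyldimethylsilyl)oxy]-4,5-dimethoxy-3,7-dimethyloct-1-ene | COc1cc(Br)c(OC)c(c1)[C@H](O[Si](C)(C)C(C)(C)C)[C@@H](C)C[C@H](OC)[C@H](OC)[C@@H](C)C=C | intermediate
13 | 2-methylprop-2-enal (methacrolein) | CC(=C)C=O | starting material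
14 | (2E,4S,5R,6S,8S,9R)-9-(3-bromo-2,5-dimethoxyphenyl)-9-[(tert-butyldimethylsilyl)oxy]-5,6-dimethoxy-2,4,8-trimethylnon-2-enal | COc1cc(Br)c(OC)c(c1)[C@H](O[Si](C)(C)C(C)(C)C)[C@@H](C)C[C@H](OC)[C@H](OC)[C@@H](C)/C=C(C)/C=O | intermediate
15 | but-3-yn-2-ol (the appropriate enantiomer; the structures do not show the hand of 15–17) | C#CC(C)O | starting material
16 | but-3-yn-2-yl methanesulfonate | C#CC(C)OS(C)(=O)=O | intermediate
17 | tributyl(buta-1,2-dien-1-yl)stannane | [H]C([Sn](CCCC)(CCCC)CCCC)=C=C([H])C | intermediate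
18 | (3S,4R,5E,7S,8R,9S,11S,12R)-12-(3-bromo-2,5-dimethoxyphenyl)-12-[(tert-butyldimethylsilyl)oxy]-8,9-dimethoxy-3,5,7,11-tetramethyldodec-5-en-1-yn-4-ol | COc1cc(Br)c(OC)c(c1)[C@H](O[Si](C)(C)C(C)(C)C)[C@@H](C)C[C@H](OC)[C@H](OC)[C@@H](C)/C=C(C)/[C@H](O)[C@@H](C)C#C | intermediate
19 | diethyl 2-methylpropanedioate | CCOC(=O)C(C)C(=O)OCC | starting material
20 | triiodomethane (iodoform) | IC(I)I | starting material
21 | diethyl 2-(diiodomethyl)-2-methylpropanedioate | CCOC(=O)C(C)(C(I)I)C(=O)OCC | intermediate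
22 | (E)-3-iodo-2-methylprop-2-enoic acid | I/C=C(\C)C(O)=O | intermediate
23 | (E)-3-iodo-2-methylprop-2-enoyl chloride | I/C=C(\C)C(Cl)=O | intermediate
24 | (E)-3-iodo-2-methylprop-2-enamide | I/C=C(\C)C(N)=O | intermediate
25 | (2E,6S,7R,8E,10S,11R,12S,14S,15R)-15-(3-bromo-2,5-dimethoxyphenyl)-15-[(tert-butyldimethylsilyl)oxy]-7-hydroxy-11,12-dimethoxy-2,6,8,10,14-pentamethylpentadeca-2,8-dien-4-ynamide | COc1cc(Br)c(OC)c(c1)[C@H](O[Si](C)(C)C(C)(C)C)[C@@H](C)C[C@H](OC)[C@H](OC)[C@@H](C)/C=C(C)/[C@H](O)[C@@H](C)C#C/C=C(\C)C(N)=O | intermediate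
26 | (2E,4Z,6S,7R,8E,10S,11R,12S,14S,15R)-15-(3-bromo-2,5-dimethoxyphenyl)-15-[(tert-butyldimethylsilyl)oxy]-7-hydroxy-11,12-dimethoxy-2,6,8,10,14-pentamethylpentadeca-2,4,8-trienamide | COc1cc(Br)c(OC)c(c1)[C@H](O[Si](C)(C)C(C)(C)C)[C@@H](C)C[C@H](OC)[C@H](OC)[C@@H](C)/C=C(C)/[C@H](O)[C@@H](C)/C=C\C=C(/C)C(N)=O | intermediate
27 | macrolactam: amide N of 26 bonded to the arene carbon that carried Br; 2E,4Z,8E; 6S,7R,10S,11R,12S,14S,15R; 7-OH; 11,12-di-OMe; 15-OTBS; arene di-OMe | COc1cc2c(OC)c(c1)[C@H](O[Si](C)(C)C(C)(C)C)[C@@H](C)C[C@H](OC)[C@H](OC)[C@@H](C)/C=C(C)/[C@H](O)[C@@H](C)/C=C\C=C(/C)C(=O)N2 | intermediate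
28 | 7-O-[(trichloroacetyl)carbamoyl] derivative of 27 (same stereodescriptors) | COc1cc2c(OC)c(c1)[C@H](O[Si](C)(C)C(C)(C)C)[C@@H](C)C[C@H](OC)[C@H](OC)[C@@H](C)/C=C(C)/[C@H](OC(=O)NC(=O)C(Cl)(Cl)Cl)[C@@H](C)/C=C\C=C(/C)C(=O)N2 | intermediate
29 | 7-O-carbamoyl derivative of 27 (15-OTBS; arene di-OMe; same stereodescriptors) | COc1cc2c(OC)c(c1)[C@H](O[Si](C)(C)C(C)(C)C)[C@@H](C)C[C@H](OC)[C@H](OC)[C@@H](C)/C=C(C)/[C@H](OC(N)=O)[C@@H](C)/C=C\C=C(/C)C(=O)N2 | intermediate
30 | para-quinone macrolactam (15-OTBS; C7 carbamate; same stereodescriptors) | O=C1C=C2C(=O)C(=C1)[C@H](O[Si](C)(C)C(C)(C)C)[C@@H](C)C[C@H](OC)[C@H](OC)[C@@H](C)/C=C(C)/[C@H](OC(N)=O)[C@@H](C)/C=C\C=C(/C)C(=O)N2 | intermediate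
31 | para-quinone macrolactam with free 15-OH (quinone form of the target) | O=C1C=C2C(=O)C(=C1)[C@H](O)[C@@H](C)C[C@H](OC)[C@H](OC)[C@@H](C)/C=C(C)/[C@H](OC(N)=O)[C@@H](C)/C=C\C=C(/C)C(=O)N2 | intermediate
32 | CNP0532580.1: hydroquinone macrolactam; 2E,4Z,8E; 6S,7R,10S,11R,12S,14S,15R; 7-OC(O)NH2; 11,12-di-OMe; 15-OH | Oc1cc2c(O)c(c1)[C@H](O)[C@@H](C)C[C@H](OC)[C@H](OC)[C@@H](C)/C=C(C)/[C@H](OC(N)=O)[C@@H](C)/C=C\C=C(/C)C(=O)N2 | target

**Step count**

Total: 23 steps. Longest linear sequence: 18 steps (steps 1–11, 14, 18–23). Side branches: steps 12–13 (allenylstannane 17) and steps 15–17 (iodoamide 24).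

**Three steps most likely to fail, with fallbacks**

Step 2 is the least certain. High ee and cis selectivity are unproven for a β-alkyl enal with this aldehyde, and crotonaldehyde self-annulation competes. The fallback sets out from 2 and comes back at 4. Aldehyde 2 is crotylated with (Z)-crotylboronic acid pinacol ester under (R)-TRIP catalysis to the syn alcohol (1R,2S)-1-(3-bromo-2,5-dimethoxyphenyl)-2-methylbut-3-en-1-ol F1. Hydroboration of the vinyl group with 9-BBN and NaBO3 work-up gives (1R,2S)-1-(3-bromo-2,5-dimethoxyphenyl)-2-methylbutane-1,4-diol F2. TEMPO/PhI(OAc)2 then oxidises the primary alcohol and the resulting lactol in one pot to lactone 4.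

Step 14 is the second risk: the syn/anti ratio on a hindered enal and the handling of the allenyltin reagent. The fallback sets out from 14 and comes back at 26. Enal 14 is crotylated with (Z)-crotylboronic acid pinacol ester and (R)-TRIP to the syn homoallylic alcohol F3. Acryloyl chloride and Et3N give the acrylate F4. Ring-closing metathesis with second-generation Grubbs catalyst gives the (5S,6R)-5-methyl-5,6-dihydro-2H-pyran-2-one F5, whose ring fixes the C4=C5 Z geometry. Reduction with i-Bu2AlH at −78 °C gives the lactol F6. Wittig olefination with Ph3P=C(CH3)C(O)NH2 opens the lactol to the (2E,4Z)-dienamide 26.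

Step 20 is the third risk: macrocyclic N-arylation of a hindered, electron-rich aryl bromide, with possible diene isomerisation at 100 °C. The fallback sets out from 18 and comes back at 27. Sonogashira coupling of 18 with acid 22 gives the enynoic acid F7. Semi-reduction with Zn dust activated with Cu(OAc)2 and AgNO3 gives the (2E,4Z)-dienoic acid F8. CuI/L-proline-mediated amination of the aryl bromide with aqueous NH3 and K2CO3 in DMSO gives the anilino acid F9. BOP-Cl/i-Pr2NEt macrolactamisation in toluene at high dilution gives 27.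

**Further compounds**

F1 | step 2 | (1R,2S)-1-(3-bromo-2,5-dimethoxyphenyl)-2-methylbut-3-en-1-ol | COc1cc(Br)c(OC)c(c1)[C@H](O)[C@@H](C)C=C
F2 | step 2 | (1R,2S)-1-(3-bromo-2,5-dimethoxyphenyl)-2-methylbutane-1,4-diol | COc1cc(Br)c(OC)c(c1)[C@H](O)[C@@H](C)CCO
F3 | step 14 | syn homoallylic alcohol: terminal vinyl analogue of 18 (6S,7R; C5=C4H2) | COc1cc(Br)c(OC)c(c1)[C@H](O[Si](C)(C)C(C)(C)C)[C@@H](C)C[C@H](OC)[C@H](OC)[C@@H](C)/C=C(C)/[C@H](O)[C@@H](C)C=C
F4 | step 14 | acrylate ester of F3 at C7–O | COc1cc(Br)c(OC)c(c1)[C@H](O[Si](C)(C)C(C)(C)C)[C@@H](C)C[C@H](OC)[C@H](OC)[C@@H](C)/C=C(C)/[C@H](OC(=O)C=C)[C@@H](C)C=C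
F5 | step 14 | (5S,6R)-5-methyl-6-alkenyl-5,6-dihydro-2H-pyran-2-one (C3–C7 lactone) | COc1cc(Br)c(OC)c(c1)[C@H](O[Si](C)(C)C(C)(C)C)[C@@H](C)C[C@H](OC)[C@H](OC)[C@@H](C)/C=C(C)/[C@@H]1OC(=O)C=C[C@@H]1C
F6 | step 14 | lactol of F5 (anomer mixture) | COc1cc(Br)c(OC)c(c1)[C@H](O[Si](C)(C)C(C)(C)C)[C@@H](C)C[C@H](OC)[C@H](OC)[C@@H](C)/C=C(C)/[C@@H]1OC(O)C=C[C@@H]1C
F7 | step 20 | enynoic acid: carboxylic acid analogue of 25 | COc1cc(Br)c(OC)c(c1)[C@H](O[Si](C)(C)C(C)(C)C)[C@@H](C)C[C@H](OC)[C@H](OC)[C@@H](C)/C=C(C)/[C@H](O)[C@@H](C)C#C/C=C(\C)C(O)=O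
F8 | step 20 | (2E,4Z)-dienoic acid: carboxylic acid analogue of 26 | COc1cc(Br)c(OC)c(c1)[C@H](O[Si](C)(C)C(C)(C)C)[C@@H](C)C[C@H](OC)[C@H](OC)[C@@H](C)/C=C(C)/[C@H](O)[C@@H](C)/C=C\C=C(/C)C(O)=O
F9 | step 20 | anilino acid: F8 with NH2 in place of Br | COc1cc(N)c(OC)c(c1)[C@H](O[Si](C)(C)C(C)(C)C)[C@@H](C)C[C@H](OC)[C@H](OC)[C@@H](C)/C=C(C)/[C@H](O)[C@@H](C)/C=C\C=C(/C)C(O)=O
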